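**Assumptions and remarks on the chemistry**

- The target is taken as the (2S)-flavanone. Every intermediate is drawn with the same spatial arrangement at the carbinol carbon; the descriptor stays S throughout (O > aryl > CH2 > H).
- The open chain and its folding were checked atom by atom (nine chain carbons, oxygen on C2, C4, C8a, C7, C5, prenyl on C8, S at C2). No constitution or configuration had to be corrected.
- One design change was made. C5 leaves as dimethylamine and not as an alcohol, so the C7/C6/C5 terminus is a dimethylamino-enone (a vinylogous amide). An alkoxy-enone next to a free 1,3-diketone is the classical precursor of a 4-pyranone under acid: the enol oxygen on C8a would reach C5 before the C2 hydroxyl reaches C8a. The vinylogous amide is a far weaker electrophile in cold dilute acid, is isolable, and is made in one step. Skeleton, bonds formed and rings closed are unchanged.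
- C8 of the open-chain diketone is enolisable and becomes sp2, so that compound is handled as a mixture of C8 epimers and enol tautomers.

## Structural features

Sophoranone is a flavanone: ring A (benzo) is fused to ring C (a 2,3-dihydro-4H-pyran-4-one) through C4a–C8a, and ring B is attached at C2. C2 is the only stereocentre; it is benzylic, bears O1 and has no stereogenic neighbour. Ring A carries 7-OH and a prenyl group on C8, between O1 and the 7-oxygen; ring B carries 4'-OH flanked by two prenyl groups. The C2–O1 bond is fragile: it lies β to the C4 ketone (base opens it to the chalcone) and is para-oxygenated benzylic (strong acid ionises it), and either event racemises C2. The three trisubstituted alkenes sit ortho to phenols, so hydrogenation, electrophilic oxidants and hot strong acid (chroman formation) are excluded. The real difficulties are making and keeping C2 as one enantiomer and placing the ring A prenyl on C8 and not on C6. The key step exploits the chain C2–C3–C4–C4a–C8a–C8–C7–C6–C5, oxygenated on every second carbon. Rings C and A are this polyketone folded by an O1–C8a condensation and a C4a–C5 aldol, and C8 is the central carbon of the C8a/C7 1,3-diketone, so the prenyl position is fixed in the open chain.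

## Logic of the disconnections

**20 ⇒ 19.** The 4'-O–CH2 bond of the acetal is cut. Ring B oxygen must be masked through the enolate steps, and an acetal twisted by two ortho prenyl groups is a poor π-donor, which protects C2 from ionisation in the acid cascade. The forward step must be acidic enough to cleave an aryl acetal but not to cyclise prenyl onto phenol.

**19 ⇒ 16.** O1–C8a and C4a–C5 are cut. This unfolds rings C and A into one open chain and reduces the problem to carbonyl chemistry. The gain is two rings, no aromatic prenylation on ring A and an untouched C2–O bond. The demand is order: O1–C8a must form before anything attacks C5.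

**16 ⇒ 10 + 13.** C8a–C8 and the O–Si bond are cut. The C8a carbonyl of 16 is the lactone carbonyl of 10, its ring oxygen is the C2 oxygen, and C8 is the only enolisable carbon of 13. Two fragments of similar size result. The forward step needs two equivalents of enolate (the product diketone is acidic), carbonyl addition faster than γ-deprotonation of 10, and trapping of the released alkoxide.

**13 ⇒ 11 + 12.** The C6=C5 bond is cut. The prenyl group is already present in 11 and C5 comes from 12. The forward condensation must take place at the methyl and not at the methylene group of 11.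

**10 ⇒ 8.** The enol O–CH3 bond and the lactone acyl–oxygen bond are cut. The dioxinone of 8 is a masked β-keto acid that the carbinol oxygen can acylate. The forward step needs a base mild enough not to open the lactone by elimination.

**8 ⇒ 4 + 6; 6 ⇒ 5.** C2–C3 is cut. This is the only stereogenic bond formation and it is placed on a simple aromatic aldehyde under catalyst control. The demand is high facial selectivity and γ-regioselectivity of the dienolate.

**4 ⇒ 2 + 3; 2 ⇒ 1.** The two aryl–CH2 bonds and the acetal O–CH2 bond are cut. Both prenyl groups enter in one operation on a symmetrical di-iodide. The demand is linear (α) allyl transfer and tolerance of the aldehyde.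

## Other disconnections considered

**Alternative 1:** The cut is C4a–C4, C4–C3 and O1–C2, back to the iodophenol A2, the arylacetylene A3 and carbon monoxide. In the forward step PdCl2(PPh3)2, reduced in situ to zerovalent palladium, would carbonylate A2, couple the acyl-palladium with A3 and, through amine addition to the ynone, close ring C as flavone A1. In its favour: the reaction type is well established, it is highly convergent, the prenyl groups should be inert, and A3 is one homologation away from 4. On precedent for ring construction and on convergence it is the better of the two plans. Against it here: A1 is achiral, so C2 must be set afterwards by enantioselective 1,4-reduction of a β-aryl chromone. That is a sluggish, cross-conjugated acceptor. A copper hydride would have to avoid 1,2-reduction, and the flavanone enolate it generates can expel the phenoxide and racemise. Hydrogenation is excluded by the three alkenes. A2 also needs a regiocontrolled C-prenylation between two oxygens. Step count would be about equal. The chosen plan is weaker on precedent for its key step but sets C2 in an ordinary aldehyde addition and settles the C8 regiochemistry in an open chain.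

**Alternative 2:** The cut is C4–C4a, back to the bromoaryl ether Weinreb amide A5. In the forward step t-BuLi would exchange bromine for lithium at low temperature and the aryllithium would attack the amide carbon to give A4. In its favour: Parham-type closures onto Weinreb amides are known for chroman-4-ones, over-addition is blocked by the chelate, and C2 with its C–O bond is in place before the ring closes at −78 °C or below. On stereochemical integrity during ring closure it is the equal or the better of the chosen plan. Against it here: A5 needs an ether bond between a para-alkoxybenzylic secondary carbon and a phenol flanked by bromine and prenyl. A Mitsunobu inversion there would be slow and liable to ionisation. The β-aryloxy amide can lose phenoxide by E1cB if the base deprotonates instead of exchanging. Ring A must again be built as a tetrasubstituted arene, and two protecting groups are removed at the end. The route would be three or four steps longer than the chosen one.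

**Alternative 3:** The cut is C2–C3, back to the benzyl aryl ether A7. In the forward step Ag2O would oxidise A7 to the para-quinone methide A8, and a chiral primary amine–thiourea would form the enamine of the acetyl group, whose C3 adds to C2 to give A6. In its favour: the ring closure and the stereocentre are made together under catalyst control, ring B needs no protecting group, and the sequence would be as short as or shorter than the chosen one. On step economy it is at least the equal. Against it here: A8 carries an aryloxy group on the methide carbon, which makes it a vinylogous ester, less electrophilic and open to hydrolysis. Prenyl groups stabilise a quinone methide much less than tert-butyl groups. The amine can add to A8 itself. The free 4'-hydroxyl of A6 allows reversible opening of C2–O1 under the basic conditions, which would erode the selectivity. Both key steps lack close precedent; the chosen one keeps C2 out of the bond-forming events.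

Key step: step 8

## Route

**Step 1**
Reactants: 1 4-hydroxy-3,5-diiodobenzaldehyde
Product: 2 3,5-diiodo-4-(methoxymethoxy)benzaldehyde
Conditions: MOMCl, iPr2NEt, CH2Cl2, 0 °C → rt
Reagents that add atoms: chloromethyl methyl ether, COCCl
Why: O-alkylation of an acidic phenol (Williamson type); the phenoxide, made more acidic by two iodines and the para-formyl group, should react cleanly with the reactive chloride.

**Step 2**
Reactants: 2 3,5-diiodo-4-(methoxymethoxy)benzaldehyde; 3 tributyl(3-methylbut-2-en-1-yl)stannane
Product: 4 4-(methoxymethoxy)-3,5-bis(3-methylbut-2-en-1-yl)benzaldehyde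
Conditions: 3 (2.5 equiv), Pd(PPh3)4 (5 mol%), DMF, 90 °C
Reagents that add atoms: none
Why: Twofold Stille coupling; both C–I bonds are activated by the para-formyl group, the aldehyde and the acetal are tolerated, and reductive elimination from the allyl(aryl)palladium intermediate at the less substituted terminus should give the linear prenyl isomer.

**Step 3**
Reactants: 5 2,2,6-trimethyl-4H-1,3-dioxin-4-one
Product: 6 2,2-dimethyl-6-methylidene-4-(trimethylsilyloxy)-6H-1,3-dioxine
Conditions: LiN(iPr)2, THF, −78 °C; Me3SiCl, −78 → 0 °C
Reagents that add atoms: chlorotrimethylsilane, C[Si](C)(C)Cl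
Why: Kinetic γ-deprotonation of the vinylogous ester and O-silylation give the silyl dienol ether, the standard nucleophile for vinylogous Mukaiyama aldol reactions.

**Step 4**
Reactants: 4 4-(methoxymethoxy)-3,5-bis(3-methylbut-2-en-1-yl)benzaldehyde; 6 2,2-dimethyl-6-methylidene-4-(trimethylsilyloxy)-6H-1,3-dioxine
Product: 8 6-{(2S)-2-hydroxy-2-[4-(methoxymethoxy)-3,5-bis(3-methylbut-2-en-1-yl)phenyl]ethyl}-2,2-dimethyl-4H-1,3-dioxin-4-one, via trimethylsilyl ether of the aldol adduct 7 (not isolated)
Conditions: Cu(OTf)2 (5 mol%), (R)-Tol-BINAP (5.5 mol%), Bu4N[Ph3SiF2] (10 mol%), THF, −78 °C; then 1 M HCl, THF, 0 °C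
Reagents that add atoms: none
Why: Catalytic asymmetric vinylogous Mukaiyama aldol through a chiral copper dienolate, which attacks through its γ-carbon; C2 is set by the ligand, Si-face attack giving the (S)-carbinol. The (R)-ligand is chosen on the expectation, by analogy with simple aromatic aldehydes, that it delivers this face; the sense is to be confirmed by correlation before scale-up, and the antipodal ligand used if it is the opposite.

**Step 5**
Reactants: 8 6-{(2S)-2-hydroxy-2-[4-(methoxymethoxy)-3,5-bis(3-methylbut-2-en-1-yl)phenyl]ethyl}-2,2-dimethyl-4H-1,3-dioxin-4-one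
Product: 10 (6S)-4-methoxy-6-[4-(methoxymethoxy)-3,5-bis(3-methylbut-2-en-1-yl)phenyl]-5,6-dihydro-2H-pyran-2-one, via 4-hydroxy lactone 9 (not isolated)
Conditions: K2CO3, MeOH, rt; evaporate; Me2SO4, K2CO3, acetone, rt
Reagents that add atoms: dimethyl sulfate, COS(=O)(=O)OC
Why: Base-induced lactonisation (the carbinol oxygen acylates on the dioxinone carbonyl with loss of acetone), then O-methylation of the cyclic β-keto lactone enolate; this is the established sequence to 4-methoxy-5,6-dihydropyran-2-ones, and the C–O bond at the stereocentre is not broken.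

**Step 6**
Reactants: 11 6-methylhept-5-en-2-one; 12 N,N-dimethylformamide dimethyl acetal
Product: 13 (1E)-1-(dimethylamino)-7-methylocta-1,6-dien-3-one
Conditions: 12 (1.5 equiv), neat, 100 °C, MeOH distilled off
Reagents that add atoms: none
Why: Condensation of an amide acetal with a methyl ketone (enaminone formation); the methyl group should react in preference to the methylene for steric reasons and the E isomer is the stable one, so the prenyl-bearing C8 and the masked C5 are obtained in one step.

**Step 7**
Reactants: 10 (6S)-4-methoxy-6-[4-(methoxymethoxy)-3,5-bis(3-methylbut-2-en-1-yl)phenyl]-5,6-dihydro-2H-pyran-2-one; 13 (1E)-1-(dimethylamino)-7-methylocta-1,6-dien-3-one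
Product: 16 (1S,3E,8E)-9-(dimethylamino)-3-methoxy-1-[4-(methoxymethoxy)-3,5-bis(3-methylbut-2-en-1-yl)phenyl]-6-(3-methylbut-2-en-1-yl)-1-[(triethylsilyl)oxy]nona-3,8-diene-5,7-dione, via lithium enolate of the enaminone 14 (not isolated), via ring-opened dilithium alkoxide diketonate 15 (not isolated)
Conditions: 13 (2.3 equiv), LiN(iPr)2 (2.3 equiv), THF, −78 °C; 10, −78 → −30 °C; Et3SiCl (3 equiv), −78 → 0 °C; aq. NH4Cl
Reagents that add atoms: chlorotriethylsilane, CC[Si](Cl)(CC)CC
Why: Claisen-type acylation of a ketone lithium enolate by a lactone; 13 can only be deprotonated at C8, collapse of the tetrahedral intermediate releases the C2 alkoxide, and the second equivalent of enolate deprotonates the new 1,3-diketone, which drives the acylation. The alkoxide is then silylated in the same flask, and any silyl enol ether on the diketone is lost on aqueous work-up.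

**Step 8**
Reactants: 16 (1S,3E,8E)-9-(dimethylamino)-3-methoxy-1-[4-(methoxymethoxy)-3,5-bis(3-methylbut-2-en-1-yl)phenyl]-6-(3-methylbut-2-en-1-yl)-1-[(triethylsilyl)oxy]nona-3,8-diene-5,7-dione
Product: 19 (2S)-7-hydroxy-2-[4-(methoxymethoxy)-3,5-bis(3-methylbut-2-en-1-yl)phenyl]-8-(3-methylbut-2-en-1-yl)-2,3-dihydro-4H-chromen-4-one, via desilylated hydroxy diketone 17 (not isolated), via dihydropyranone 18 (not isolated)
Conditions: 1 M aq. HCl/THF (1:4), 0 °C → rt (desilylation, ring C); then 45 °C (ring A)
Reagents that add atoms: water, O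
Why: Proposed new method: cold dilute acid cleaves the triethylsilyl ether, and the freed C2 hydroxyl adds to the C8a ketone in a 6-exo-trig hemiketalisation; ionisation to the 4-methoxy-dihydropyranylium ion and hydrolysis at C4 give the 2,3-dihydro-4H-pyran-4-one 18 (ring C). This is a Stork–Danheiser-type transposition whose closest known relatives are the acid cyclodehydrations of δ-hydroxy β-diketones and δ-hydroxy β-alkoxy enones. On warming, the vinylogous amide is activated by O-protonation or hydrolysed to the β-keto aldehyde, and the vinylogous-ester carbon C4a attacks C5 in a 6-endo-trig closure (ring A), the closest known relative being the aldol aromatisation of 3,5,7-tricarbonyl chains to resorcinols. Loss of dimethylamine and enolisation of the C7 ketone through C8–H give the phenol with the prenyl group already on C8. No stereocentre is created; C2 should keep its configuration because its C–O bond is never broken and the twisted, doubly ortho-substituted acetal oxygen gives little support to benzylic ionisation. The selectivity needed is O1–C8a before any attack on C5, because the C8a enol oxygen or C4a reaching C5 first would lead to a 4-pyranone or to a ring-A-first dihydrochalcone. The dimethylamino group is meant to secure this: it makes C5 a much weaker electrophile than C8a in cold acid and holds the C7 carbonyl as a non-nucleophilic O-protonated vinylogous amide. The diketo form, favoured for a 2-alkyl 1,3-diketone in aqueous medium, offers little enol oxygen, and once ring C exists C4a is the only nucleophilic carbon six atoms from C5.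

**Step 9**
Reactants: 19 (2S)-7-hydroxy-2-[4-(methoxymethoxy)-3,5-bis(3-methylbut-2-en-1-yl)phenyl]-8-(3-methylbut-2-en-1-yl)-2,3-dihydro-4H-chromen-4-one
Product: 20 sophoranone, (2S)-7-hydroxy-2-[4-hydroxy-3,5-bis(3-methylbut-2-en-1-yl)phenyl]-8-(3-methylbut-2-en-1-yl)-2,3-dihydro-4H-chromen-4-one
Conditions: 3 M aq. HCl/MeOH (1:5), 40 °C
Reagents that add atoms: none
Why: Acid-catalysed acetal exchange removes the aryl methoxymethyl ether; no base is present, so C2 is not opened to the chalcone, and dilute acid at this temperature should leave the ortho-prenyl phenols uncyclised.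

## Compound list

1 | 4-hydroxy-3,5-diiodobenzaldehyde | O=Cc1cc(I)c(O)c(I)c1 | starting material
2 | 3,5-diiodo-4-(methoxymethoxy)benzaldehyde | COCOc1c(I)cc(C=O)cc1I | intermediate
3 | tributyl(3-methylbut-2-en-1-yl)stannane | CCCC[Sn](CCCC)(CCCC)CC=C(C)C | starting material
4 | 4-(methoxymethoxy)-3,5-bis(3-methylbut-2-en-1-yl)benzaldehyde | COCOc1c(CC=C(C)C)cc(C=O)cc1CC=C(C)C | intermediate
5 | 2,2,6-trimethyl-4H-1,3-dioxin-4-one | CC1=CC(=O)OC(C)(C)O1 | starting material
6 | 2,2-dimethyl-6-methylidene-4-(trimethylsilyloxy)-6H-1,3-dioxine | C=C1C=C(O[Si](C)(C)C)OC(C)(C)O1 | intermediate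
7 | 2,2-dimethyl-6-{(2S)-2-[4-(methoxymethoxy)-3,5-bis(3-methylbut-2-en-1-yl)phenyl]-2-(trimethylsilyloxy)ethyl}-4H-1,3-dioxin-4-one | CC(C)=CCc1cc([C@@H](O[Si](C)(C)C)CC2=CC(=O)OC(C)(C)O2)cc(CC=C(C)C)c1OCOC | intermediate (not isolated)
8 | 6-{(2S)-2-hydroxy-2-[4-(methoxymethoxy)-3,5-bis(3-methylbut-2-en-1-yl)phenyl]ethyl}-2,2-dimethyl-4H-1,3-dioxin-4-one | CC(C)=CCc1cc([C@@H](O)CC2=CC(=O)OC(C)(C)O2)cc(CC=C(C)C)c1OCOC | intermediate
9 | (6S)-4-hydroxy-6-[4-(methoxymethoxy)-3,5-bis(3-methylbut-2-en-1-yl)phenyl]-5,6-dihydro-2H-pyran-2-one | CC(C)=CCc1cc([C@@H]2CC(O)=CC(=O)O2)cc(CC=C(C)C)c1OCOC | intermediate (not isolated)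
10 | (6S)-4-methoxy-6-[4-(methoxymethoxy)-3,5-bis(3-methylbut-2-en-1-yl)phenyl]-5,6-dihydro-2H-pyran-2-one | CC(C)=CCc1cc([C@@H]2CC(OC)=CC(=O)O2)cc(CC=C(C)C)c1OCOC | intermediate
11 | 6-methylhept-5-en-2-one | CC(C)=CCCC(C)=O | starting material
12 | N,N-dimethylformamide dimethyl acetal | COC(OC)N(C)C | starting material
13 | (1E)-1-(dimethylamino)-7-methylocta-1,6-dien-3-one | CC(C)=CCCC(=O)/C=C/N(C)C | intermediate
14 | lithium (1E)-1-(dimethylamino)-7-methylocta-1,3,6-trien-3-olate | CC(C)=CCC=C([O-])/C=C/N(C)C.[Li+] | intermediate (not isolated)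
15 | dilithium salt (C2 alkoxide and C8a/C7 diketonate) of (1S,3E,8E)-9-(dimethylamino)-1-hydroxy-3-methoxy-1-[4-(methoxymethoxy)-3,5-bis(3-methylbut-2-en-1-yl)phenyl]-6-(3-methylbut-2-en-1-yl)nona-3,8-diene-5,7-dione | CC(C)=CCc1cc([C@@H]([O-])C/C(OC)=C\C(=O)C(CC=C(C)C)=C([O-])/C=C/N(C)C)cc(CC=C(C)C)c1OCOC.[Li+].[Li+] | intermediate (not isolated)
16 | (1S,3E,8E)-9-(dimethylamino)-3-methoxy-1-[4-(methoxymethoxy)-3,5-bis(3-methylbut-2-en-1-yl)phenyl]-6-(3-methylbut-2-en-1-yl)-1-[(triethylsilyl)oxy]nona-3,8-diene-5,7-dione (C6 epimers and enol tautomers) | CC(C)=CCc1cc([C@@H](O[Si](CC)(CC)CC)C/C(OC)=C\C(=O)C(CC=C(C)C)C(=O)/C=C/N(C)C)cc(CC=C(C)C)c1OCOC | intermediate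
17 | (1S,3E,8E)-9-(dimethylamino)-1-hydroxy-3-methoxy-1-[4-(methoxymethoxy)-3,5-bis(3-methylbut-2-en-1-yl)phenyl]-6-(3-methylbut-2-en-1-yl)nona-3,8-diene-5,7-dione | CC(C)=CCc1cc([C@@H](O)C/C(OC)=C\C(=O)C(CC=C(C)C)C(=O)/C=C/N(C)C)cc(CC=C(C)C)c1OCOC | intermediate (not isolated)
18 | (2S)-6-[(1E)-1-(dimethylamino)-7-methyl-3-oxoocta-1,6-dien-4-yl]-2-[4-(methoxymethoxy)-3,5-bis(3-methylbut-2-en-1-yl)phenyl]-2,3-dihydro-4H-pyran-4-one | CC(C)=CCc1cc([C@@H]2CC(=O)C=C(C(CC=C(C)C)C(=O)/C=C/N(C)C)O2)cc(CC=C(C)C)c1OCOC | intermediate (not isolated)
19 | (2S)-7-hydroxy-2-[4-(methoxymethoxy)-3,5-bis(3-methylbut-2-en-1-yl)phenyl]-8-(3-methylbut-2-en-1-yl)-2,3-dihydro-4H-chromen-4-one | CC(C)=CCc1cc([C@@H]2CC(=O)c3ccc(O)c(CC=C(C)C)c3O2)cc(CC=C(C)C)c1OCOC | intermediate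
20 | sophoranone, (2S)-7-hydroxy-2-[4-hydroxy-3,5-bis(3-methylbut-2-en-1-yl)phenyl]-8-(3-methylbut-2-en-1-yl)-2,3-dihydro-4H-chromen-4-one | CC(C)=CCc1cc([C@@H]2CC(=O)c3ccc(O)c(CC=C(C)C)c3O2)cc(CC=C(C)C)c1O | target

## Step count and least certain steps

Total: 9 steps. Longest linear sequence: 7 steps (steps 1, 2, 4, 5, 7, 8, 9 from compound 1).

**Step 8 (key step).** The ordering of events may fail. An enol oxygen of the C8a/C7 diketone may cyclise onto C5, or the C7 oxygen onto C4 with loss of methanol, before the C2 hydroxyl has closed ring C; both paths end in 4-pyranones. C4a may also reach C5 first, after which ring C could only close through dehydration to the chalcone and unselective re-addition. The second of these oxygen cyclisations is not blocked by the design; it is only judged slower than attack of the sp3 hydroxyl. All of these run under the same acid. Further risks are ionisation or β-elimination at C2 and partial loss of the acetal on prolonged warming.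
Fallback (known chemistry), from 4 to 20: commercial 1-(2,4-dihydroxyphenyl)ethan-1-one is C-prenylated between its oxygens (prenyl bromide, aq. KOH) to 1-[2,4-dihydroxy-3-(3-methylbut-2-en-1-yl)phenyl]ethan-1-one F1. The non-chelated 4-hydroxyl is protected (MOMCl, K2CO3, acetone) to give 1-[2-hydroxy-4-(methoxymethoxy)-3-(3-methylbut-2-en-1-yl)phenyl]ethan-1-one F2. Claisen–Schmidt condensation of F2 with 4 (KOH, EtOH) gives the 2'-hydroxychalcone F3. Intramolecular oxa-Michael addition under a cinchona-derived bifunctional thiourea catalyst gives the (2S)-bis(methoxymethyl) flavanone F4; because selectivity on unactivated chalcones is usually modest, enrichment on a chiral stationary phase is planned. HCl/MeOH as in step 9 removes both acetals and rejoins the route at 20.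

**Step 7.** Addition to the deactivated vinylogous-carbonate carbonyl of 10 may be slow. The enolate may instead deprotonate the γ-position of 10, which opens the lactone by elimination of the carboxylate. Incomplete silylation of the alkoxide would let the hydroxy diketone cyclise during work-up.
Fallback, from 10 to 16: MeNH(OMe)·HCl/iPrMgCl (THF, −20 °C) opens the lactone to the hydroxy Weinreb amide F5. Et3SiCl/imidazole gives the silyl ether F6. F6 is added to enolate 14 (1.5 equiv, THF, −78 → −20 °C); the tetrahedral chelate persists until work-up, so no second equivalent is consumed and no alkoxide is released, and aqueous work-up gives 16.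

**Step 4.** Facial selectivity may be insufficient or opposite to the expected sense, and the electron-rich aldehyde may react slowly, letting the uncatalysed background reaction lower the selectivity.
Fallback, from 4 to 9: SnCl2-catalysed Roskamp homologation of 4 with ethyl diazoacetate gives the β-keto ester F7. Noyori-type transfer hydrogenation with RuCl(p-cymene)[(S,S)-TsDPEN] and HCO2H/Et3N, which leaves the prenyl alkenes alone and has a secure sense for aryl ketones, should give the (S)-β-hydroxy ester F8. Claisen condensation with excess LiCH2CO2Me (from methyl acetate and LiN(iPr)2, −78 °C) gives the δ-hydroxy β-keto ester F9. K2CO3/MeOH lactonises F9 to 9, which is methylated as in step 5.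

**Step 2.** The second coupling may be incomplete next to the first prenyl group, and allyl transfer may occur with allylic transposition or with protodeiodination.
Fallback, from 2 to 4: (MeO)3CH with pyridinium p-toluenesulfonate in MeOH converts 2 into the dimethyl acetal F10. Two rounds of iodine–magnesium exchange (iPrMgCl·LiCl, −40 °C), each followed by prenyl bromide with catalytic Li2CuCl4, give the diprenyl acetal F11. Aqueous AcOH/THF hydrolyses F11 to 4 without touching the aryl acetal.

## Further compounds

F1 | step 8 | 1-[2,4-dihydroxy-3-(3-methylbut-2-en-1-yl)phenyl]ethan-1-one | CC(=O)c1ccc(O)c(CC=C(C)C)c1O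
F2 | step 8 | 1-[2-hydroxy-4-(methoxymethoxy)-3-(3-methylbut-2-en-1-yl)phenyl]ethan-1-one | CC(=O)c1ccc(OCOC)c(CC=C(C)C)c1O
F3 | step 8 | (2E)-1-[2-hydroxy-4-(methoxymethoxy)-3-(3-methylbut-2-en-1-yl)phenyl]-3-[4-(methoxymethoxy)-3,5-bis(3-methylbut-2-en-1-yl)phenyl]prop-2-en-1-one | CC(C)=CCc1cc(/C=C/C(=O)c2ccc(OCOC)c(CC=C(C)C)c2O)cc(CC=C(C)C)c1OCOC
F4 | step 8 | (2S)-7-(methoxymethoxy)-2-[4-(methoxymethoxy)-3,5-bis(3-methylbut-2-en-1-yl)phenyl]-8-(3-methylbut-2-en-1-yl)-2,3-dihydro-4H-chromen-4-one | CC(C)=CCc1cc([C@@H]2CC(=O)c3ccc(OCOC)c(CC=C(C)C)c3O2)cc(CC=C(C)C)c1OCOC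
F5 | step 7 | (2E,5S)-5-hydroxy-N,3-dimethoxy-5-[4-(methoxymethoxy)-3,5-bis(3-methylbut-2-en-1-yl)phenyl]-N-methylpent-2-enamide | CC(C)=CCc1cc([C@@H](O)C/C(OC)=C\C(=O)N(C)OC)cc(CC=C(C)C)c1OCOC
F6 | step 7 | (2E,5S)-N,3-dimethoxy-5-[4-(methoxymethoxy)-3,5-bis(3-methylbut-2-en-1-yl)phenyl]-N-methyl-5-[(triethylsilyl)oxy]pent-2-enamide | CC(C)=CCc1cc([C@@H](O[Si](CC)(CC)CC)C/C(OC)=C\C(=O)N(C)OC)cc(CC=C(C)C)c1OCOC
F7 | step 4 | ethyl 3-[4-(methoxymethoxy)-3,5-bis(3-methylbut-2-en-1-yl)phenyl]-3-oxopropanoate | CCOC(=O)CC(=O)c1cc(CC=C(C)C)c(OCOC)c(CC=C(C)C)c1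
F8 | step 4 | ethyl (3S)-3-hydroxy-3-[4-(methoxymethoxy)-3,5-bis(3-methylbut-2-en-1-yl)phenyl]propanoate | CCOC(=O)C[C@H](O)c1cc(CC=C(C)C)c(OCOC)c(CC=C(C)C)c1
F9 | step 4 | methyl (5S)-5-hydroxy-5-[4-(methoxymethoxy)-3,5-bis(3-methylbut-2-en-1-yl)phenyl]-3-oxopentanoate | COC(=O)CC(=O)C[C@H](O)c1cc(CC=C(C)C)c(OCOC)c(CC=C(C)C)c1
F10 | step 2 | 5-(dimethoxymethyl)-1,3-diiodo-2-(methoxymethoxy)benzene | COCOc1c(I)cc(C(OC)OC)cc1I
F11 | step 2 | 5-(dimethoxymethyl)-2-(methoxymethoxy)-1,3-bis(3-methylbut-2-en-1-yl)benzene | COCOc1c(CC=C(C)C)cc(C(OC)OC)cc1CC=C(C)C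
A1 | alternative 1 | 7-(methoxymethoxy)-2-[4-(methoxymethoxy)-3,5-bis(3-methylbut-2-en-1-yl)phenyl]-8-(3-methylbut-2-en-1-yl)-4H-chromen-4-one | CC(C)=CCc1cc(-c2cc(=O)c3ccc(OCOC)c(CC=C(C)C)c3o2)cc(CC=C(C)C)c1OCOC
A2 | alternative 1 | 6-iodo-3-(methoxymethoxy)-2-(3-methylbut-2-en-1-yl)phenol | COCOc1ccc(I)c(O)c1CC=C(C)C
A3 | alternative 1 | 5-ethynyl-2-(methoxymethoxy)-1,3-bis(3-methylbut-2-en-1-yl)benzene | C#Cc1cc(CC=C(C)C)c(OCOC)c(CC=C(C)C)c1
A4 | alternative 2 | (2S)-2-[4-(methoxymethoxy)-3,5-bis(3-methylbut-2-en-1-yl)phenyl]-8-(3-methylbut-2-en-1-yl)-7-[(triisopropylsilyl)oxy]-2,3-dihydro-4H-chromen-4-one | CC(C)=CCc1cc([C@@H]2CC(=O)c3ccc(O[Si](C(C)C)(C(C)C)C(C)C)c(CC=C(C)C)c3O2)cc(CC=C(C)C)c1OCOC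
A5 | alternative 2 | (3S)-3-{2-bromo-6-(3-methylbut-2-en-1-yl)-5-[(triisopropylsilyl)oxy]phenoxy}-N-methoxy-3-[4-(methoxymethoxy)-3,5-bis(3-methylbut-2-en-1-yl)phenyl]-N-methylpropanamide | CC(C)=CCc1cc([C@H](CC(=O)N(C)OC)Oc2c(Br)ccc(O[Si](C(C)C)(C(C)C)C(C)C)c2CC=C(C)C)cc(CC=C(C)C)c1OCOC
A6 | alternative 3 | (2S)-2-[4-hydroxy-3,5-bis(3-methylbut-2-en-1-yl)phenyl]-7-(methoxymethoxy)-8-(3-methylbut-2-en-1-yl)-2,3-dihydro-4H-chromen-4-one | CC(C)=CCc1cc([C@@H]2CC(=O)c3ccc(OCOC)c(CC=C(C)C)c3O2)cc(CC=C(C)C)c1O
A7 | alternative 3 | 1-[2-{[4-hydroxy-3,5-bis(3-methylbut-2-en-1-yl)phenyl]methoxy}-4-(methoxymethoxy)-3-(3-methylbut-2-en-1-yl)phenyl]ethan-1-one | CC(=O)c1ccc(OCOC)c(CC=C(C)C)c1OCc1cc(CC=C(C)C)c(O)c(CC=C(C)C)c1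
A8 | alternative 3 | 4-{[2-acetyl-5-(methoxymethoxy)-6-(3-methylbut-2-en-1-yl)phenoxy]methylidene}-2,6-bis(3-methylbut-2-en-1-yl)cyclohexa-2,5-dien-1-one | CC(=O)c1ccc(OCOC)c(CC=C(C)C)c1OC=C1C=C(CC=C(C)C)C(=O)C(CC=C(C)C)=C1
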